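**Strategy.** Ring A of the target is an unfunctionalised cyclohexane whose quaternary carbons C4 (gem-dimethyl) and C10 (angular methyl) both adjoin the ring-fusion methine C5, which in turn adjoins oxygenated C6 of ring B (labdane numbering). Read backwards, C4=C5–C6=O is a β,β-dimethyl enone and C10=C1–C2=C3 a diene. Everything rests on one thermal intramolecular Diels–Alder reaction of the acyclic trienone CH2=CH–CH=C(CH3)–C9(OSiMe3)(C≡CSiMe3)–C8H(CH3)–CH2–CO–CH=C(CH3)2, which forms C3–C4 and C5–C10, closes rings A and B together and creates both quaternary carbons. C8 and C9, set in one sparteine-mediated homoaldol step, are relayed to C10 and C5 there, and to C6 afterwards.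

Key step: step 10

Remark on numbering: labdane numbering is used for all intermediates (ring A = C1–C5 and C10; ring B = C5–C10; side chain C11–C16 on C9).

Remark on step 5: the sense of induction is assumed to follow the accepted course of the sparteine-mediated crotyl carbamate homoaldol reaction ((−)-sparteine gives the S lithium compound by crystallisation, titanation inverts, addition is syn-SE′ through a chair); on that basis (+)-sparteine is the enantiomer required here.

Step 1
Reactants: 1 acrolein; 2 ethyl 2-(triphenyl-λ5-phosphanylidene)propanoate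
Product: 3 ethyl (2E)-2-methylpenta-2,4-dienoate
Conditions: CH2Cl2, 0 → 23 °C
Reagents that add atoms: none
Why: Wittig olefination with the stabilised ylide should give the E alkene, placing the ester carbon (C9) trans and the C10 methyl cis to the vinyl group, which is the diene geometry the cycloaddition needs.

Step 2
Reactants: 3 ethyl (2E)-2-methylpenta-2,4-dienoate
Product: 4 (2E)-N-methoxy-N,2-dimethylpenta-2,4-dienamide
Conditions: MeNHOMe·HCl, iPrMgCl, THF, −20 °C
Reagents that add atoms: N,O-dimethylhydroxylamine hydrochloride, CNOC.Cl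
Why: The chloromagnesium amide attacks the ester carbonyl (Weinreb amide formation) and should leave the diene untouched.

Step 3
Reactants: 4 (2E)-N-methoxy-N,2-dimethylpenta-2,4-dienamide
Product: 5 (4E)-4-methyl-1-(trimethylsilyl)hepta-4,6-dien-1-yn-3-one
Conditions: HC≡CSiMe3, n-BuLi, THF, −78 °C; then 4, −78 → −30 °C; AcOH, −78 °C
Reagents that add atoms: (trimethylsilyl)acetylene, C#C[Si](C)(C)C
Why: The lithium acetylide adds once because the chelated tetrahedral intermediate survives until the cold acidic quench (Weinreb ketone synthesis), which also prevents conjugate addition of the liberated amine to the ynone.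

Step 4
Reactants: 6 (E)-but-2-en-1-ol; 7 N,N-diisopropylcarbamoyl chloride
Product: 8 (E)-but-2-en-1-yl N,N-diisopropylcarbamate
Conditions: pyridine, 90 °C
Reagents that add atoms: none
Why: O-Carbamoylation of the allylic alcohol by acyl substitution at the carbamoyl chloride.

Step 5
Reactants: 8 (E)-but-2-en-1-yl N,N-diisopropylcarbamate; 5 (4E)-4-methyl-1-(trimethylsilyl)hepta-4,6-dien-1-yn-3-one
Product: 11 (1Z,3R,4R,5E)-4-hydroxy-3,5-dimethyl-4-[(trimethylsilyl)ethynyl]octa-1,5,7-trien-1-yl N,N-diisopropylcarbamate, via lithiated carbamate 9 (not isolated), via titanated carbamate 10 (not isolated)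
Conditions: n-BuLi, (+)-sparteine, pentane/cyclohexane, −78 °C (crystallisation); Ti(OiPr)4, −78 °C; then 5, −78 → −20 °C; aq. NH4Cl
Reagents that add atoms: none
Why: Sparteine-mediated lithiation with crystallisation-driven dynamic resolution should give the R lithium compound 9, titanation inverts it to 10, and 10 adds through its γ-carbon to the ketone in a closed chair (asymmetric homoaldol reaction) with the crotyl methyl and the branched dienyl group equatorial and the slim alkynyl group axial, which sets C8 (R) and C9 (R) in one event and delivers C6 as a Z enol carbamate at the aldehyde oxidation level.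

Step 6
Reactants: 11 homoaldol adduct
Product: 12 (1Z,3R,4R,5E)-3,5-dimethyl-4-[(trimethylsilyl)ethynyl]-4-[(trimethylsilyl)oxy]octa-1,5,7-trien-1-yl N,N-diisopropylcarbamate
Conditions: Me3SiOTf, 2,6-lutidine, CH2Cl2, −78 °C
Reagents that add atoms: trimethylsilyl trifluoromethanesulfonate, C[Si](C)(C)OS(=O)(=O)C(F)(F)F
Why: Silyl triflate with a hindered base silylates the tertiary alcohol under basic conditions, which blocks ionisation of the doubly activated carbinol and later hemiketal formation with the C6 ketone.

Step 7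
Reactants: 12 silyl ether
Product: 13 (3R,4R,5E)-3,5-dimethyl-4-[(trimethylsilyl)ethynyl]-4-[(trimethylsilyl)oxy]octa-5,7-dienal
Conditions: LiAlH4, THF, 0 °C; EtOAc, then aq. potassium sodium tartrate
Reagents that add atoms: none
Why: Hydride attacks the carbamoyl carbonyl (reductive carbamate cleavage), the enolate leaves as its aluminium enolate and is protonated on work-up, so the C6 aldehyde is unveiled without acid and without touching the silyl groups, the diene or C8/C9.

Step 8
Reactants: 13 aldehyde; 14 2-methylprop-1-en-1-ylmagnesium bromide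
Product: 15 (6R,7R,8E)-2,6,8-trimethyl-7-[(trimethylsilyl)ethynyl]-7-[(trimethylsilyl)oxy]undeca-2,8,10-trien-4-ol (mixture of C4 carbinol epimers)
Conditions: THF, −78 → 0 °C; aq. NH4Cl
Reagents that add atoms: none
Why: 1,2-Addition of the alkenyl Grignard reagent brings in C5 and C4 with both methyls; the new carbinol centre (C6 of the target) forms as a mixture that the next step erases.

Step 9
Reactants: 15 allylic alcohol
Product: 16 (6R,7R,8E)-2,6,8-trimethyl-7-[(trimethylsilyl)ethynyl]-7-[(trimethylsilyl)oxy]undeca-2,8,10-trien-4-one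
Conditions: MnO2, CH2Cl2, 23 °C
Reagents that add atoms: none
Why: MnO2 oxidises the allylic alcohol selectively to the β,β-dimethyl enone under neutral conditions that should leave the silyl ether and the diene intact.

Step 10
Reactants: 16 trienone
Product: 19 9α-hydroxy-13,14,15,16-tetranorlabd-1-en-11-yn-6-one (5α-H, 8α-methyl, 10β-methyl), via bis-silyl trans-fused adduct 17 (not isolated), via bis-silyl cis-fused adduct 18 (not isolated)
Conditions: PhMe (0.01 M), BHT, 170 °C, sealed tube; then NaOMe, MeOH, 50 °C
Reagents that add atoms: none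
Why: Heating brings the E-diene (C10=C1–C2=C3, HOMO, largest coefficient at unsubstituted C3) and the tethered β,β-dimethyl enone (C4=C5–C6=O, LUMO, largest coefficient at C4) into a concerted, asynchronous normal-demand [4+2] cycloaddition in which C3–C4 leads and C5–C10 follows, the closest known type being the type 1 intramolecular Diels–Alder reaction of 1,7,9-decatrien-3-ones. Ring A is closed by the cycloaddition itself (both new σ-bonds, C1=C2 left behind), and ring B is closed by the C5–C10 bond as a six-membered ring through a chair-like four-carbon tether (C6–C9) with the C6 carbonyl exo to the diene, which gives the trans ring fusion. C10 is set by the diene face: C8 places its methyl equatorial in that chair (the other face would force a 1,3-diaxial clash between the C8 and C10 methyls), and C9 keeps its silyloxy group in the diene plane with the slim alkynyl group anti to the incoming dienophile, so both tether centres select the same face. C5 is set by the exo orientation, since the endo mode would push C4 with its two methyls into a 1,3-diaxial relation with the C9 oxygen; any endo adduct 18 shares C10 and should be epimerised at C5 (α to the C6 ketone) to the trans-fused ketone by the methoxide that also removes both silyl groups. The step needs periselectivity, diene-face selectivity and exo selectivity: the first is secured because the alkyne on C9 cannot reach the diene and the enone is the only activated 2π partner, the others by the C8/C9 substitution and, for C5, by thermodynamic funnelling, while dilution and BHT suppress dimerisation and polymerisation.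

Step 11
Reactants: 19 hydroxy ynyl ketone
Product: 20 13,14,15,16-tetranorlabda-1,11-diene-6β,9α-diol
Conditions: LiAlH4, THF, 0 → 60 °C; aq. potassium sodium tartrate
Reagents that add atoms: none
Why: Hydride should attack the C6 ketone from the α-face, because the β-face is screened by the axial methyls on C10 and C4, giving the axial 6β-alcohol, and the C9 alkoxyaluminium hydride delivers hydride intramolecularly to the ethynyl group (trans-hydroalumination of a propargylic alcohol), giving the vinyl group on protonolysis.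

Step 12
Reactants: 20 diol
Product: 21 6β-acetoxy-13,14,15,16-tetranorlabda-1,11-dien-9α-ol
Conditions: Ac2O, DMAP, pyridine, 50 °C
Reagents that add atoms: acetic anhydride, CC(=O)OC(C)=O
Why: DMAP-catalysed acylation esterifies the secondary 6β-hydroxyl, while the tertiary C9 hydroxyl flanked by C8 and quaternary C10 is too hindered to react.

Step 13
Reactants: 21 acetate; 22 3-bromofuran-2(5H)-one
Product: 24 6β-acetoxy-9α-hydroxylabda-1,13-dien-16,15-olide, via B-alkyl borane 23 (not isolated)
Conditions: 9-BBN-H, THF, 0 → 23 °C; then 22, PdCl2(dppf), AsPh3, Cs2CO3, DMF/H2O, 23 °C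
Reagents that add atoms: none
Why: 9-BBN-H adds anti-Markovnikov and only to the monosubstituted vinyl group (the cis-disubstituted ring alkene next to quaternary C10 is far slower), and the primary alkylborane undergoes B-alkyl Suzuki–Miyaura coupling with the α-bromobutenolide to form C12–C13.

Step 14
Reactants: 24 dienolide
Product: 25 (5S,6R,8R,9R,10S)-6-acetoxy-9-hydroxylabd-13-en-16,15-olide (target)
Conditions: H2 (1 atm), RhCl(PPh3)3, benzene/EtOH, 23 °C
Reagents that add atoms: none
Why: RhCl(PPh3)3 should hydrogenate the isolated cis-disubstituted C1=C2 bond much faster than the conjugated, trisubstituted butenolide alkene (homogeneous hydrogenation), saturating ring A without creating or disturbing a stereocentre.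

**Compound list**

1 | acrolein | C=CC=O | starting material
2 | ethyl 2-(triphenyl-λ5-phosphanylidene)propanoate | CCOC(=O)C(C)=P(c1ccccc1)(c1ccccc1)c1ccccc1 | starting material
3 | ethyl (2E)-2-methylpenta-2,4-dienoate | C=C/C=C(\C)C(=O)OCC | intermediate
4 | (2E)-N-methoxy-N,2-dimethylpenta-2,4-dienamide | C=C/C=C(\C)C(=O)N(C)OC | intermediate
5 | (4E)-4-methyl-1-(trimethylsilyl)hepta-4,6-dien-1-yn-3-one | C=C/C=C(\C)C(=O)C#C[Si](C)(C)C | intermediate
6 | (E)-but-2-en-1-ol | C/C=C/CO | starting material
7 | N,N-diisopropylcarbamoyl chloride | CC(C)N(C(C)C)C(=O)Cl | starting material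
8 | (E)-but-2-en-1-yl N,N-diisopropylcarbamate | C/C=C/COC(=O)N(C(C)C)C(C)C | intermediate
9 | (R,E)-1-lithiobut-2-en-1-yl N,N-diisopropylcarbamate, formed as its (+)-sparteine complex | C/C=C/[C@@H]([Li])OC(=O)N(C(C)C)C(C)C | intermediate
10 | (S,E)-1-(triisopropoxytitanio)but-2-en-1-yl N,N-diisopropylcarbamate (tetravalent titanium) | C/C=C/[C@H]([Ti](OC(C)C)(OC(C)C)OC(C)C)OC(=O)N(C(C)C)C(C)C | intermediate
11 | (1Z,3R,4R,5E)-4-hydroxy-3,5-dimethyl-4-[(trimethylsilyl)ethynyl]octa-1,5,7-trien-1-yl N,N-diisopropylcarbamate | C=C/C=C(\C)[C@@](O)(C#C[Si](C)(C)C)[C@H](C)/C=C\OC(=O)N(C(C)C)C(C)C | intermediate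
12 | (1Z,3R,4R,5E)-3,5-dimethyl-4-[(trimethylsilyl)ethynyl]-4-[(trimethylsilyl)oxy]octa-1,5,7-trien-1-yl N,N-diisopropylcarbamate | C=C/C=C(\C)[C@@](O[Si](C)(C)C)(C#C[Si](C)(C)C)[C@H](C)/C=C\OC(=O)N(C(C)C)C(C)C | intermediate
13 | (3R,4R,5E)-3,5-dimethyl-4-[(trimethylsilyl)ethynyl]-4-[(trimethylsilyl)oxy]octa-5,7-dienal | C=C/C=C(\C)[C@@](O[Si](C)(C)C)(C#C[Si](C)(C)C)[C@H](C)CC=O | intermediate
14 | 2-methylprop-1-en-1-ylmagnesium bromide | CC(C)=C[Mg]Br | starting material
15 | (6R,7R,8E)-2,6,8-trimethyl-7-[(trimethylsilyl)ethynyl]-7-[(trimethylsilyl)oxy]undeca-2,8,10-trien-4-ol, C4 epimers | C=C/C=C(\C)[C@@](O[Si](C)(C)C)(C#C[Si](C)(C)C)[C@H](C)CC(O)C=C(C)C | intermediate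
16 | (6R,7R,8E)-2,6,8-trimethyl-7-[(trimethylsilyl)ethynyl]-7-[(trimethylsilyl)oxy]undeca-2,8,10-trien-4-one | C=C/C=C(\C)[C@@](O[Si](C)(C)C)(C#C[Si](C)(C)C)[C@H](C)CC(=O)C=C(C)C | intermediate
17 | 9α-(trimethylsilyloxy)-12-(trimethylsilyl)-13,14,15,16-tetranorlabd-1-en-11-yn-6-one (5α-H, trans-fused) | O=C1C[C@@H](C)[C@](O[Si](C)(C)C)(C#C[Si](C)(C)C)[C@@]2(C)C=CCC(C)(C)[C@H]12 | intermediate
18 | C5 epimer of 17 (5β-H, cis-fused) | O=C1C[C@@H](C)[C@](O[Si](C)(C)C)(C#C[Si](C)(C)C)[C@@]2(C)C=CCC(C)(C)[C@@H]12 | intermediate
19 | 9α-hydroxy-13,14,15,16-tetranorlabd-1-en-11-yn-6-one (5α-H, 8α-methyl, 10β-methyl) | O=C1C[C@@H](C)[C@](O)(C#C)[C@@]2(C)C=CCC(C)(C)[C@H]12 | intermediate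
20 | 13,14,15,16-tetranorlabda-1,11-diene-6β,9α-diol | O[C@@H]1C[C@@H](C)[C@](O)(C=C)[C@@]2(C)C=CCC(C)(C)[C@H]12 | intermediate
21 | 6β-acetoxy-13,14,15,16-tetranorlabda-1,11-dien-9α-ol | CC(=O)O[C@@H]1C[C@@H](C)[C@](O)(C=C)[C@@]2(C)C=CCC(C)(C)[C@H]12 | intermediate
22 | 3-bromofuran-2(5H)-one | O=C1OCC=C1Br | starting material
23 | 6β-acetoxy-12-(9-borabicyclo[3.3.1]nonan-9-yl)-13,14,15,16-tetranorlabd-1-en-9α-ol | CC(=O)O[C@@H]1C[C@@H](C)[C@](O)(CCB3C4CCCC3CCC4)[C@@]2(C)C=CCC(C)(C)[C@H]12 | intermediate
24 | 6β-acetoxy-9α-hydroxylabda-1,13-dien-16,15-olide | CC(=O)O[C@@H]1C[C@@H](C)[C@](O)(CCC3=CCOC3=O)[C@@]2(C)C=CCC(C)(C)[C@H]12 | intermediate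
25 | (5S,6R,8R,9R,10S)-6-acetoxy-9-hydroxylabd-13-en-16,15-olide | CC(=O)O[C@@H]1C[C@@H](C)[C@](O)(CCC2=CCOC2=O)[C@@]2(C)CCCC(C)(C)[C@H]12 | target

**Totals.** Total step count: 14. Longest linear sequence: 13 steps (steps 1–3 and 5–14).

**Steps most likely to fail**

Step 10. The cycloaddition may be too slow, because both new bonds end at carbons that become quaternary, and prolonged heating may instead isomerise the cis-methyl diene by 1,5-hydrogen shift or erode the face selectivity. The fallback changes the dienophile to an ynone and sets out from aldehyde 13. Prop-1-ynylmagnesium bromide should give the propargylic alcohol (6R,7R,8E)-6,8-dimethyl-7-[(trimethylsilyl)ethynyl]-7-[(trimethylsilyl)oxy]undeca-8,10-dien-2-yn-4-ol F1, and MnO2 the ynone (6R,7R,8E)-6,8-dimethyl-7-[(trimethylsilyl)ethynyl]-7-[(trimethylsilyl)oxy]undeca-8,10-dien-2-yn-4-one F2. Its sp-hybridised, singly methylated C4 should cyclise at much lower temperature, under the same tether control of the diene face and with no exo/endo question, to the cyclohexa-1,4-diene enone 9α-(trimethylsilyloxy)-12-(trimethylsilyl)-13,14,15,16,19-pentanorlabda-1,4-dien-11-yn-6-one F3. Conjugate addition of Me2CuLi with Me3SiCl to the C4=C5–C6=O enone would install the second C4 methyl, and the methoxide treatment of step 10 would then set C5 and remove the silyl groups, returning to the route at 19.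

Step 5. The chair transition state may not discriminate well enough between the dienyl and alkynyl groups of ketone 5 (loss of configuration at C9), or the ynone may suffer conjugate addition. The fallback sets the two centres in separate steps and sets out from Weinreb amide 4. Reduction with iBu2AlH should give (2E)-2-methylpenta-2,4-dienal F4, to which the same titanium reagent 10 adds (aldehydes being the best-behaved homoaldol acceptors) to give the anti adduct (1Z,3R,4R,5E)-4-hydroxy-3,5-dimethylocta-1,5,7-trien-1-yl N,N-diisopropylcarbamate F5. Dess–Martin oxidation would give the ketone (1Z,3R,5E)-3,5-dimethyl-4-oxoocta-1,5,7-trien-1-yl N,N-diisopropylcarbamate F6, and Me3SiC≡CLi with CeCl3 should add anti to the alkenyl substituent of the C8 stereocentre (1,2-induction), returning to the route at 11.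

Step 14. Hydrogenation may lose chemoselectivity (the butenolide alkene is reduced as well) or stall at the hindered ring alkene. The fallback saturates ring A before the butenolide exists and sets out from acetate 21. Hydroboration with 9-BBN-H (borane 23) and oxidation with NaBO3·4H2O should give the primary alcohol 6β-acetoxy-13,14,15,16-tetranorlabd-1-ene-9α,12-diol F7, and H2 over Pd/C the saturated 6β-acetoxy-13,14,15,16-tetranorlabdane-9α,12-diol F8. I2, PPh3 and imidazole would give 6β-acetoxy-12-iodo-13,14,15,16-tetranorlabdan-9α-ol F9. A nickel-catalysed reductive cross-electrophile coupling of F9 with bromide 22 (NiBr2(dme), 4,4′-di-tert-butyl-2,2′-bipyridine, Mn powder, DMA) would form C12–C13 and return to the route at 25.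

**Further compounds**

F1 | step 10 | (6R,7R,8E)-6,8-dimethyl-7-[(trimethylsilyl)ethynyl]-7-[(trimethylsilyl)oxy]undeca-8,10-dien-2-yn-4-ol, C4 epimers | C=C/C=C(\C)[C@@](O[Si](C)(C)C)(C#C[Si](C)(C)C)[C@H](C)CC(O)C#CC
F2 | step 10 | (6R,7R,8E)-6,8-dimethyl-7-[(trimethylsilyl)ethynyl]-7-[(trimethylsilyl)oxy]undeca-8,10-dien-2-yn-4-one | C=C/C=C(\C)[C@@](O[Si](C)(C)C)(C#C[Si](C)(C)C)[C@H](C)CC(=O)C#CC
F3 | step 10 | 9α-(trimethylsilyloxy)-12-(trimethylsilyl)-13,14,15,16,19-pentanorlabda-1,4-dien-11-yn-6-one | O=C1C[C@@H](C)[C@](O[Si](C)(C)C)(C#C[Si](C)(C)C)[C@@]2(C)C=CCC(C)=C12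
F4 | step 5 | (2E)-2-methylpenta-2,4-dienal | C=C/C=C(\C)C=O
F5 | step 5 | (1Z,3R,4R,5E)-4-hydroxy-3,5-dimethylocta-1,5,7-trien-1-yl N,N-diisopropylcarbamate | C=C/C=C(\C)[C@H](O)[C@H](C)/C=C\OC(=O)N(C(C)C)C(C)C
F6 | step 5 | (1Z,3R,5E)-3,5-dimethyl-4-oxoocta-1,5,7-trien-1-yl N,N-diisopropylcarbamate | C=C/C=C(\C)C(=O)[C@H](C)/C=C\OC(=O)N(C(C)C)C(C)C
F7 | step 14 | 6β-acetoxy-13,14,15,16-tetranorlabd-1-ene-9α,12-diol | CC(=O)O[C@@H]1C[C@@H](C)[C@](O)(CCO)[C@@]2(C)C=CCC(C)(C)[C@H]12
F8 | step 14 | 6β-acetoxy-13,14,15,16-tetranorlabdane-9α,12-diol | CC(=O)O[C@@H]1C[C@@H](C)[C@](O)(CCO)[C@@]2(C)CCCC(C)(C)[C@H]12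
F9 | step 14 | 6β-acetoxy-12-iodo-13,14,15,16-tetranorlabdan-9α-ol | CC(=O)O[C@@H]1C[C@@H](C)[C@](O)(CCI)[C@@]2(C)CCCC(C)(C)[C@H]12
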